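**A one-step world.** In a one-step world of first order, amber and teal convert the same percent per minute. But at 15.0 min amber shows 28% links on a charge of 0.074 M, and teal shows 14% on 0.17 M. Amber has therefore made 0.00138 M min⁻¹ and teal 0.00159 M min⁻¹. Their mean, 0.00148 M min⁻¹, is the link rate, the c(links) made per minute with the gas held; the field calls this zero order in first end groups.

common to all: gas 11 mM (held)

|  | first end groups | remark | time |
|---|---|---|---|
| amber | 0.074 M | run made earlier |  |
| teal | 0.17 M | run made earlier |  |
| summer | 0.11 M |  | 25 min |
| dawn | 0.11 M |  | 30 min |
| midnight | 0.11 M |  | 40 min |

| run | time / min | links / % | first end groups / % |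
|---|---|---|---|
| amber | 2.00 | 3 | 99 |
| amber | 5.00 | 14 | 88 |
| amber | 10.0 | 21 | 79 |
| amber | 15.0 | 28 | 72 |
| teal | 4.00 | 4 | 98 |
| teal | 8.00 | 8 | 94 |
| teal | 12.0 | 10 | 87 |
| teal | 15.0 | 14 | 86 |

(each reading ± 2 percentage points)

- at the start none of the gas is in solution

- which of these there is most of at the end, counted by the first end groups in it, summer (first end groups / links)
- which of these there is most of at the end, counted by the first end groups in it, dawn (first end groups / links)
- which of these there is most of at the end, counted by the first end groups in it, midnight (first end groups / links)
- amount of the one of these that there is most of at the end, in percent of the first end groups charged, summer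
- amount of the one of these that there is most of at the end, in percent of the first end groups charged, dawn
- amount of the one of these that there is most of at the end, in percent of the first end groups charged, midnight

**Bench note.** These flasks hold first end groups with the gas held at 11 mM. I reckon the links alone and take first end groups as the remainder, since amber's 28% and 72% add to 100%. On 0.11 M the link rate gives 33.7% links in summer, 40.4% in dawn and 54.0% in midnight. At 37.1 min links stand at half of the charge, so midnight ends on links, 4 percentage points past half, against a reading scatter of 2 points. Leave the gas hold alone, as both runs were read at it, and add no first end groups.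

**The forecast.** It says “So the absolute rate is nearly independent of end groups”. It gives 67% first end groups for summer, 60% for dawn and 53% links for midnight. Its summer lies above my 66.3%, and its midnight below my 54.0%.

**The flasks.** Summer ends at 65.4% first end groups, dawn at 58.4% first end groups and midnight at 55.3% links.

    first end groups + second end groups → links + by-product (k = 200 M⁻¹ min⁻¹)
    gas ⇌ second end groups, rate k2*(csat - [second end groups]) (kL = 0.140 min⁻¹)
    crystals ⇌ by-product, rate k3*(cs3 - [by-product]) while solid is left; crystals form when [by-product] > cs3 (solubility = 29.0 mM, k = 9.50 min⁻¹)

**What ran.** Dawn's links give 0.00152 M min⁻¹, beside the link rate of 0.00148 M min⁻¹. In dawn the link step did half of its turnover by 15.0 min, with second end groups then at 8.76 × 10⁻⁵ M, made 1.00 times as fast as used (a quasi-steady state), and crystals did half of theirs by 24.6 min. The link rate allows 0.0444 M in 30 min, more than the 0.028 M charged to the neighbour flask that is otherwise dawn, and that neighbour ends at >99.9% links.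

The data stem from a simulated flask for an exercise; the scatter is artificial.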